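The route rests on one cut: between the vinylic CH of the E-trisubstituted C(CH3)=CH alkene and the allylic CH2 beside it, the CH2 that is homoallylic to the 1,1-disubstituted (exo-methylene) alkene. A nickel-electrocatalytic decarboxylative alkenylation joins both halves in one operation. The CH2 arrives as a primary radical from a redox-active ester; the CH arrives as an E-alkenyl iodide whose geometry comes from a syn-carboalumination. The precursors are a 4-methylenenonanoic acid carrying the (S)-methyl centre and the O-methylated E-ylidene tetronate ring, and an iodoalkene carrying the furan-3-yl ketone. The skipped 1,5-diene with its sp3–sp2 junction is the feature used; both rings are spectators. Only O-demethylation follows.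

Key step: step 15

Remark: the exocyclic alkene at the tetronate ring is taken as written, E (side chain cis to C4–O, trans to the ring oxygen), the less stable geometry; it is therefore built by a stereospecific elimination and not by equilibration.
Remark: ring numbering used below is O1, C2 (lactone C=O), C3 (methyl), C4 (oxygenated), C5 (ylidene carbon); C1' is the exocyclic carbon and C2' the methyl-bearing centre.

Step 1
Reactants: 1 (R)-4-benzyl-3-propionyloxazolidin-2-one; 2 allyl iodide
Product: 4 (R)-4-benzyl-3-[(S)-2-methylpent-4-enoyl]oxazolidin-2-one, via sodium enolate 3 (not isolated)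
Conditions: NaN(SiMe3)2, THF, −78 °C; then 2, −78 to −40 °C
Reagents that add atoms: none
Why: Evans asymmetric alkylation, in which the chelated (Z)-sodium enolate is allylated on the face away from the benzyl group, sets the (S)-methyl centre.

Step 2
Reactants: 4 (R)-4-benzyl-3-[(S)-2-methylpent-4-enoyl]oxazolidin-2-one
Product: 5 (S)-2-methylpent-4-en-1-ol
Conditions: LiBH4, MeOH (1 equiv), Et2O, 0 °C
Reagents that add atoms: none
Why: Reductive cleavage of the N-acyl oxazolidinone by hydride attack at the exocyclic carbonyl should release the primary alcohol without touching the α-centre or the alkene.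

Step 3
Reactants: 5 (S)-2-methylpent-4-en-1-ol
Product: 6 (S)-2-methylpent-4-enal
Conditions: Dess–Martin periodinane, NaHCO3, CH2Cl2, 0 °C to rt; used at once as a solution
Reagents that add atoms: none
Why: Buffered Dess–Martin oxidation should give the volatile α-branched aldehyde without epimerisation.

Step 4
Reactants: 7 ethyl 2-methyl-3-oxobutanoate
Product: 9 4-hydroxy-3-methylfuran-2(5H)-one (3-methyltetronic acid), via bromo keto ester 8 (not isolated)
Conditions: Br2 (1 equiv), CHCl3, 0 °C to rt, overnight; evaporate; neat, 110 °C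
Reagents that add atoms: none
Why: Classical tetronic acid synthesis, in which bromination with HBr-mediated migration of bromine to the terminal carbon is followed by thermal O-alkylative lactonisation with loss of bromoethane.

Step 5
Reactants: 9 4-hydroxy-3-methylfuran-2(5H)-one
Product: 10 4-methoxy-3-methylfuran-2(5H)-one
Conditions: Me2SO4, K2CO3, acetone, reflux
Reagents that add atoms: dimethyl sulfate, COS(=O)(=O)OC
Why: O-Alkylation of the tetronate anion (a vinylogous carboxylate) gives the 4-methyl ether, which masks the acidic enol through the key step.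

Step 6
Reactants: 10 4-methoxy-3-methylfuran-2(5H)-one
Product: 11 4-methoxy-3-methyl-2-(trimethylsilyloxy)furan
Conditions: Me3SiOTf, Et3N, Et2O, 0 °C; ammonium salt separated, crude product used under argon
Reagents that add atoms: trimethylsilyl triflate, C[Si](C)(C)OS(=O)(=O)C(F)(F)F
Why: Silyl dienol ether formation (O-silylation of the lactone carbonyl and loss of a C5 proton) gives the aromatic 2-silyloxyfuran, nucleophilic at C5.

Step 7
Reactants: 11 4-methoxy-3-methyl-2-(trimethylsilyloxy)furan; 6 (S)-2-methylpent-4-enal
Product: 13 (R)-5-[(1R,2S)-1-hydroxy-2-methylpent-4-en-1-yl]-4-methoxy-3-methylfuran-2(5H)-one, via TMS ether 12 (not isolated)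
Conditions: Bu4NF (anhydrous, 10 mol%), THF, −78 °C; then citric acid, MeOH, 0 °C
Reagents that add atoms: none
Why: The fluoride-catalysed vinylogous Mukaiyama aldol addition through the free furanolate should favour the 5,1'-anti (erythro) adduct, whereas the Lewis-acid manifold favours syn; the Felkin–Anh isomer is drawn, but only the C5/C1' relationship matters because both centres become sp2 in step 8, so any anti-Felkin anti isomer is carried along, and the C2' centre should survive at −78 °C.

Step 8
Reactants: 13 (R)-5-[(1R,2S)-1-hydroxy-2-methylpent-4-en-1-yl]-4-methoxy-3-methylfuran-2(5H)-one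
Product: 14 (E)-4-methoxy-3-methyl-5-[(S)-2-methylpent-4-en-1-ylidene]furan-2(5H)-one
Conditions: PPh3, DEAD, THF, 0 °C to rt
Reagents that add atoms: none
Why: Mitsunobu-type activation of the alcohol as an alkoxyphosphonium and stereospecific anti E2 loss of the C5 proton (the anti-elimination route to stereodefined γ-alkylidenebutenolides) should turn the anti adduct into the E-ylidene tetronate, with the side chain cis to C4–OMe.

Step 9
Reactants: 15 acetic acid; 16 2,3-dibromopropene
Product: 18 4-bromopent-4-enoic acid, via dilithio acetate dianion 17 (not isolated)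
Conditions: LiN(iPr)2 (2.2 equiv), THF–DMPU, 0 °C to rt; then 16, −78 °C to rt; aq HCl
Reagents that add atoms: none
Why: Carboxylic acid dianion alkylation (SN2 at the allylic CH2Br, the vinylic bromide being inert) gives the 2-bromoalkene acid in one operation.

Step 10
Reactants: 14 (E)-4-methoxy-3-methyl-5-[(S)-2-methylpent-4-en-1-ylidene]furan-2(5H)-one; 18 4-bromopent-4-enoic acid
Product: 20 (S,E)-9-(3-methoxy-4-methyl-5-oxofuran-2(5H)-ylidene)-8-methyl-4-methylenenonanoic acid, via B-alkyl-9-BBN 19 (not isolated)
Conditions: 9-BBN (1.3 equiv), THF, 0 °C to rt; then 18, Cs2CO3 (4 equiv), Pd(dppf)Cl2 (5 mol%), AsPh3 (10 mol%), DMF–H2O, rt; citric acid work-up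
Reagents that add atoms: none
Why: 9-BBN should add only to the monosubstituted terminal alkene (anti-Markovnikov hydroboration), and B-alkyl Suzuki–Miyaura coupling with the 2-bromoalkene of the caesium carboxylate builds the 1,1-disubstituted alkene at room temperature, conditions that should spare the enol lactone and its E geometry.

Step 11
Reactants: 21 pent-4-yn-1-ol
Product: 23 (E)-5-iodo-4-methylpent-4-en-1-ol, via alkenylalane 22 (not isolated)
Conditions: Me3Al (3 equiv), Cp2ZrCl2 (25 mol%), CH2Cl2, 0 °C to rt; then I2, THF, −30 to 0 °C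
Reagents that add atoms: trimethylaluminium, C[Al](C)C; iodine, II
Why: Negishi zirconium-catalysed carboalumination adds CH3 and Al syn across the terminal alkyne and iodinolysis proceeds with retention, which fixes the E geometry of the trisubstituted iodoalkene.

Step 12
Reactants: 23 (E)-5-iodo-4-methylpent-4-en-1-ol
Product: 24 (E)-5-iodo-4-methylpent-4-enal
Conditions: Dess–Martin periodinane, NaHCO3, CH2Cl2, 0 °C to rt
Reagents that add atoms: none
Why: Dess–Martin oxidation of the primary alcohol should leave the alkenyl iodide untouched.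

Step 13
Reactants: 24 (E)-5-iodo-4-methylpent-4-enal; 25 3-bromofuran
Product: 27 (E)-1-(furan-3-yl)-5-iodo-4-methylpent-4-en-1-ol (racemic at the carbinol), via 3-furyllithium 26 (not isolated)
Conditions: n-BuLi, THF, −78 °C; then 24, −78 °C; aq NH4Cl
Reagents that add atoms: none
Why: Bromine–lithium exchange at −78 °C gives 3-furyllithium, which should add to the aldehyde (1,2-addition) faster than it attacks the alkenyl iodide or isomerises; the racemic carbinol centre is removed in step 14.

Step 14
Reactants: 27 (E)-1-(furan-3-yl)-5-iodo-4-methylpent-4-en-1-ol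
Product: 28 (E)-1-(furan-3-yl)-5-iodo-4-methylpent-4-en-1-one
Conditions: Dess–Martin periodinane, NaHCO3, CH2Cl2, 0 °C to rt
Reagents that add atoms: none
Why: Dess–Martin oxidation of the furyl carbinol gives the ketone, and the furan and alkenyl iodide should tolerate the buffered reagent.

Step 15
Reactants: 20 (S,E)-9-(3-methoxy-4-methyl-5-oxofuran-2(5H)-ylidene)-8-methyl-4-methylenenonanoic acid; 28 (E)-1-(furan-3-yl)-5-iodo-4-methylpent-4-en-1-one
Product: 30 (E)-5-[(2S,9E)-13-(furan-3-yl)-2,10-dimethyl-6-methylene-13-oxotridec-9-en-1-ylidene]-4-methoxy-3-methylfuran-2(5H)-one, via NHPI ester 29 (not isolated)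
Conditions: N-hydroxyphthalimide, N,N'-diisopropylcarbodiimide, DMAP (cat.), CH2Cl2, rt; filter, evaporate; then 28, NiCl2·6H2O (20 mol%), 2,2'-bipyridine (20 mol%), AgNO3 (30 mol%), DMF, undivided cell, magnesium anode, reticulated vitreous carbon cathode, constant current, rt
Reagents that add atoms: none
Why: The NHPI ester is reduced (by low-valent nickel or at the silver-coated cathode) and loses phthalimide anion and CO2 to give the primary radical at the CH2 homoallylic to the exo-methylene, while zerovalent nickel/bipyridine inserts into the C–I bond of 28 with retention; the alkenylnickel species captures the radical and reductive elimination from trivalent nickel forms the CH2–CH= bond, the cathode returning nickel to its low-valent state as the magnesium anode is consumed. The closest known reaction type is the nickel-electrocatalytic decarboxylative alkenylation of redox-active esters with alkenyl halides used for polyene terpenoids. No ring is closed and no stereocentre is created; the (S)-methyl centre is remote from the radical and is not involved. The selectivity needed is retention of the E geometry of the C(CH3)=CH unit, secured by stereoretentive oxidative addition of the E-iodide, and chemoselectivity for the C–I bond over the ketone, the enol lactone and the furan, secured by the mild potential of the bipyridine–nickel couple. The homoallyl radical can only undergo a degenerate 3-exo closure and reopening, the ylidene tetronate and furan are too remote or too electron-rich to trap it before nickel does, and the E-alkenylnickel carbon is trans to the ketone-bearing chain and cannot add to the carbonyl.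

Step 16
Reactants: 30 (E)-5-[(2S,9E)-13-(furan-3-yl)-2,10-dimethyl-6-methylene-13-oxotridec-9-en-1-ylidene]-4-methoxy-3-methylfuran-2(5H)-one
Product: 31 (E)-5-[(2S,9E)-13-(furan-3-yl)-2,10-dimethyl-6-methylene-13-oxotridec-9-en-1-ylidene]-4-hydroxy-3-methylfuran-2(5H)-one (target)
Conditions: LiCl (10 equiv), DMSO, 55 °C; then cold dilute HCl to pH 3
Reagents that add atoms: none
Why: SN2 demethylation of the vinylogous methyl carbonate by chloride (Krapcho-type O-dealkylation, the tetronate being the leaving group) under neutral conditions should keep the E-ylidene, the exo-methylene and the furan intact, and mild acidification frees the tetronic acid.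

Compound list
1 | (R)-4-benzyl-3-propionyloxazolidin-2-one | CCC(=O)N1[C@H](Cc2ccccc2)COC1=O | starting material
2 | allyl iodide (3-iodoprop-1-ene) | C=CCI | starting material
3 | sodium (Z)-enolate of 1 | C/C=C(\[O-])N1[C@H](Cc2ccccc2)COC1=O.[Na+] | intermediate
4 | (R)-4-benzyl-3-[(S)-2-methylpent-4-enoyl]oxazolidin-2-one | C=CC[C@H](C)C(=O)N1[C@H](Cc2ccccc2)COC1=O | intermediate
5 | (S)-2-methylpent-4-en-1-ol | C=CC[C@H](C)CO | intermediate
6 | (S)-2-methylpent-4-enal | C=CC[C@H](C)C=O | intermediate
7 | ethyl 2-methyl-3-oxobutanoate (ethyl 2-methylacetoacetate) | CCOC(=O)C(C)C(C)=O | starting material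
8 | ethyl 4-bromo-2-methyl-3-oxobutanoate | CCOC(=O)C(C)C(=O)CBr | intermediate
9 | 4-hydroxy-3-methylfuran-2(5H)-one (3-methyltetronic acid) | CC1=C(O)COC1=O | intermediate
10 | 4-methoxy-3-methylfuran-2(5H)-one | COC1=C(C)C(=O)OC1 | intermediate
11 | 4-methoxy-3-methyl-2-(trimethylsilyloxy)furan | COc1coc(O[Si](C)(C)C)c1C | intermediate
12 | (R)-4-methoxy-3-methyl-5-[(1R,2S)-2-methyl-1-(trimethylsilyloxy)pent-4-en-1-yl]furan-2(5H)-one | C=CC[C@H](C)[C@@H](O[Si](C)(C)C)[C@H]1OC(=O)C(C)=C1OC | intermediate
13 | (R)-5-[(1R,2S)-1-hydroxy-2-methylpent-4-en-1-yl]-4-methoxy-3-methylfuran-2(5H)-one (5,1'-anti adduct) | C=CC[C@H](C)[C@@H](O)[C@H]1OC(=O)C(C)=C1OC | intermediate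
14 | (E)-4-methoxy-3-methyl-5-[(S)-2-methylpent-4-en-1-ylidene]furan-2(5H)-one | C=CC[C@H](C)/C=C1/OC(=O)C(C)=C1OC | intermediate
15 | acetic acid | CC(=O)O | starting material
16 | 2,3-dibromopropene | C=C(Br)CBr | starting material
17 | dilithium dianion of acetic acid (dilithium ethene-1,1-diolate) | C=C(O[Li])O[Li] | intermediate
18 | 4-bromopent-4-enoic acid | C=C(Br)CCC(=O)O | intermediate
19 | 9-[(S,E)-5-(3-methoxy-4-methyl-5-oxofuran-2(5H)-ylidene)-4-methylpentyl]-9-borabicyclo[3.3.1]nonane | C12CCCC(CCC1)B2CCC[C@H](C)/C=C3/OC(=O)C(C)=C3OC | intermediate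
20 | (S,E)-9-(3-methoxy-4-methyl-5-oxofuran-2(5H)-ylidene)-8-methyl-4-methylenenonanoic acid | C=C(CCC(=O)O)CCC[C@H](C)/C=C1/OC(=O)C(C)=C1OC | intermediate
21 | pent-4-yn-1-ol | C#CCCCO | starting material
22 | dimethylaluminium (E)-5-(dimethylalumanyl)-4-methylpent-4-en-1-olate | C[Al](C)OCCC/C(C)=C/[Al](C)C | intermediate
23 | (E)-5-iodo-4-methylpent-4-en-1-ol | OCCC/C(C)=C/I | intermediate
24 | (E)-5-iodo-4-methylpent-4-enal | O=CCC/C(C)=C/I | intermediate
25 | 3-bromofuran | Brc1ccoc1 | starting material
26 | 3-furyllithium | [Li]c1ccoc1 | intermediate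
27 | (E)-1-(furan-3-yl)-5-iodo-4-methylpent-4-en-1-ol (racemic carbinol) | OC(CC/C(C)=C/I)c1ccoc1 | intermediate
28 | (E)-1-(furan-3-yl)-5-iodo-4-methylpent-4-en-1-one | O=C(CC/C(C)=C/I)c1ccoc1 | intermediate
29 | 1,3-dioxoisoindolin-2-yl (S,E)-9-(3-methoxy-4-methyl-5-oxofuran-2(5H)-ylidene)-8-methyl-4-methylenenonanoate | C=C(CCC(=O)ON2C(=O)c3ccccc3C2=O)CCC[C@H](C)/C=C1/OC(=O)C(C)=C1OC | intermediate
30 | (E)-5-[(2S,9E)-13-(furan-3-yl)-2,10-dimethyl-6-methylene-13-oxotridec-9-en-1-ylidene]-4-methoxy-3-methylfuran-2(5H)-one | C=C(CC/C=C(\C)CCC(=O)c1ccoc1)CCC[C@H](C)/C=C1/OC(=O)C(C)=C1OC | intermediate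
31 | (E)-5-[(2S,9E)-13-(furan-3-yl)-2,10-dimethyl-6-methylene-13-oxotridec-9-en-1-ylidene]-4-hydroxy-3-methylfuran-2(5H)-one | C=C(CC/C=C(\C)CCC(=O)c1ccoc1)CCC[C@H](C)/C=C1/OC(=O)C(C)=C1O | target

Total step count: 16.
Longest linear sequence: 8 steps (steps 1, 2, 3, 7, 8, 10, 15, 16; the branch through steps 4, 5, 6 is equally long).

Steps most likely to fail

Step 7. The simple diastereoselection may not favour the anti adduct with this 3-methyl-4-methoxy furan, and the basic furanolate may epimerise the α-branched aldehyde before it adds. The fallback sets out from 11 and 6: a BF3·OEt2-promoted vinylogous Mukaiyama aldol addition (CH2Cl2, −78 °C; non-basic, syn-selective open transition state) should give the 5,1'-syn adduct (S)-5-[(1R,2S)-1-hydroxy-2-methylpent-4-en-1-yl]-4-methoxy-3-methylfuran-2(5H)-one F1. A stereospecific syn-elimination with the Burgess reagent (benzene, 50 °C) then converts the syn adduct into the same E-alkene, and the route is rejoined at 14.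

Step 8. The concerted anti-elimination may leak into an E1cB pathway through the furanolate, eroding the E geometry towards the more stable Z isomer, or the activated alcohol may be captured by the hydrazide in an SN2 reaction. The fallback sets out from 13: mesylation (MsCl, Et3N, CH2Cl2, −20 °C) gives (1R,2S)-1-[(R)-3-methoxy-4-methyl-5-oxo-2,5-dihydrofuran-2-yl]-2-methylpent-4-en-1-yl methanesulfonate F2, and DBU-mediated elimination deliberately gives the thermodynamic (Z)-4-methoxy-3-methyl-5-[(S)-2-methylpent-4-en-1-ylidene]furan-2(5H)-one F3. Irradiation (350 nm, MeCN) should set up a photostationary E/Z mixture from which the E isomer is separated by chromatography while F3 is recycled; the route is rejoined at 14.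

Step 15. Reduction or dimerisation of the primary radical and protodeiodination of the alkenyl iodide may outrun the cross-coupling. The fallback is a two-electron Negishi sp3–sp2 coupling that sets out from 20. The acid is converted (N-hydroxypyridine-2-thione, DCC, dark) into its Barton ester 2-thioxopyridin-1(2H)-yl (S,E)-9-(3-methoxy-4-methyl-5-oxofuran-2(5H)-ylidene)-8-methyl-4-methylenenonanoate F4. Photolysis with CHI3 (Barton decarboxylative iodination) gives (E)-5-[(S)-8-iodo-2-methyl-6-methyleneoctylidene]-4-methoxy-3-methylfuran-2(5H)-one F5, and zinc dust with LiCl in THF gives the alkylzinc iodide [(S,E)-8-(3-methoxy-4-methyl-5-oxofuran-2(5H)-ylidene)-7-methyl-3-methyleneoctyl]zinc iodide F6. Pd(dppf)Cl2-catalysed coupling of F6 with 28 rejoins the route at 30.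

Further compounds
F1 | step 7 | (S)-5-[(1R,2S)-1-hydroxy-2-methylpent-4-en-1-yl]-4-methoxy-3-methylfuran-2(5H)-one | C=CC[C@H](C)[C@@H](O)[C@@H]1OC(=O)C(C)=C1OC
F2 | step 8 | (1R,2S)-1-[(R)-3-methoxy-4-methyl-5-oxo-2,5-dihydrofuran-2-yl]-2-methylpent-4-en-1-yl methanesulfonate | C=CC[C@H](C)[C@@H](OS(C)(=O)=O)[C@H]1OC(=O)C(C)=C1OC
F3 | step 8 | (Z)-4-methoxy-3-methyl-5-[(S)-2-methylpent-4-en-1-ylidene]furan-2(5H)-one | C=CC[C@H](C)/C=C1\OC(=O)C(C)=C1OC
F4 | step 15 | 2-thioxopyridin-1(2H)-yl (S,E)-9-(3-methoxy-4-methyl-5-oxofuran-2(5H)-ylidene)-8-methyl-4-methylenenonanoate | C=C(CCC(=O)On2ccccc2=S)CCC[C@H](C)/C=C1/OC(=O)C(C)=C1OC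
F5 | step 15 | (E)-5-[(S)-8-iodo-2-methyl-6-methyleneoctylidene]-4-methoxy-3-methylfuran-2(5H)-one | C=C(CCI)CCC[C@H](C)/C=C1/OC(=O)C(C)=C1OC
F6 | step 15 | [(S,E)-8-(3-methoxy-4-methyl-5-oxofuran-2(5H)-ylidene)-7-methyl-3-methyleneoctyl]zinc iodide | C=C(CC[Zn]I)CCC[C@H](C)/C=C1/OC(=O)C(C)=C1OC
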